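## Structural features

The target joins three units at one methine carbon: C8 of ring A of a (2R,3S)-flavan-3-ol (the (+)-catechin skeleton, rings A, C and B), a 3,4-dihydroxyphenyl ring, and C2 of a 4,6-dihydroxy-2,3-dihydrobenzofuran. There are four stereocentres: C2 and C3 of flavan ring C, which are those of the natural flavanol, and the exocyclic diarylmethine (R) bonded directly to benzofuran C2 (S), so an acyclic and a ring stereocentre stand side by side. Ring A and the benzofuran arene are phloroglucinol-type rings and the other two are catechols. The nine phenols oxidise in air, the free flavanol epimerises at C2 in base, and the ipso carbon C8, flanked by O7 and O1, is nucleophilic enough to migrate towards any cationic centre two atoms away. The real difficulty is the vicinal methine/C2 pair, which cannot be taken from the chiral pool, together with the need to make bonds beside ring A without aryl shifts. Benzofuran C3 is an unsubstituted benzylic CH2 on C3a, and C2 carries the ring oxygen O1. That pattern is what a carbene carbon on the arene (a former aldehyde carbon on C3a) leaves when it inserts into the O–CH2 group of an aryl 2,2-diarylethyl ether, and the key step forms C2–C3 in this way.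

## Logic of the disconnections

24 ⇒ 23 ⇒ 22. Seven O–benzyl bonds and then two O–Si bonds are cut. The phenols and the 3-hydroxyl must be masked through organometallic and carbene chemistry; benzyl ethers leave by neutral hydrogenolysis with only a volatile by-product. The two silyl ethers sit on the ring that will carry the carbene, where an O–CH2 group is not allowed. The forward demand is that the benzylic C–O bond of ring C and the dihydrofuran survive hydrogenolysis.

22 ⇒ 19. The C2–C3 bond of the dihydrobenzofuran is cut. C3 is a bare methylene and C2 an ether carbon, the retron of a carbene insertion into an ether α-C–H bond. This removes the five-membered ring and one stereocentre and leaves an acyclic aryl alkyl ether. The forward step must choose the 1,5 position over the doubly benzylic 1,6 position and one of the two diastereotopic hydrogens beside the methine.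

19 ⇒ 18 ⇒ 13 + 17. The C=N bond and then the aryl–O bond (not the alkyl–O bond) are cut. Cutting on the arene side makes the CH2–O carbon of 13 a nucleophile only, so no leaving group is ever placed β to the electron-rich ring of 13, where aryl migration or elimination would follow. The gain is convergence: 17 is a simple arene and 13 holds all stereocentres made so far. The forward coupling must favour C–O reductive elimination over β-hydride elimination and tolerate the formyl and silyl groups.

17 ⇒ 16 ⇒ 14. Two O–Si bonds and the aryl–CHO bond are cut, leading to a commercial bromoresorcinol. Formylation must go para to one hydroxyl and ortho to the other.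

13 ⇒ 11. The primary alcohol carbon is traced to the internal carbon of a vinyl group, with one carbon excised in the forward sense. A vinyl group is the natural by-product of an SN2′ construction of the methine. The transient aldehyde 12 must be reduced before it can enolise.

11 ⇒ 4 + 8. The bond between C8 of ring A and the methine is cut. This creates the only stereocentre that comes from neither the chiral pool nor the key step, under reagent control. The hindered ring is made the nucleophile (through 10) and the moderately electron-rich cinnamyl unit the electrophile, because the reverse polarity would need an allylic halide conjugated to a trialkoxyarene, which ionises too easily. The forward step needs γ-selectivity and face selectivity.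

8 ⇒ 6 ⇒ 5. The C–Cl bond, with allylic transposition, and the carbinol–vinyl bond are cut, reaching a commercial aldehyde. The forward steps only need to end at the conjugated (E)-chloride.

4 ⇒ 3 ⇒ 2 ⇒ 1. The C8–Br bond and five O–benzyl bonds are cut, back to the natural flavanol that supplies C2 and C3 of ring C. Bromination must choose C8 over C6, and benzylation must avoid base-induced epimerisation.

## Other disconnections considered

Alternative 1: The cut is through C4–C3 and O1–C2 of flavan ring C. In the forward step the salicyl alcohol A3 would lose water to an ortho-quinone methide on ring A, which would add the enol acetate A2 under a chiral phosphoric acid to give A1. A1 is the hepta-O-benzyl 3-O-acetate with a free 7-hydroxyl: by count it has seven benzyl ethers (two on the benzofuran, two on each catechol ring, one at C5).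
- In favour: one step would form a ring, two bonds and two stereocentres. The 2,3-trans relation follows from the (E)-alkene in a suprafacial [4+2] addition. No diazo compound is needed.
- Against: the stereocentres it makes are the two that the chosen plan simply buys with 1, and the methine/C2 pair is left untouched. The methide carbon is unsubstituted, so dimerisation and trapping by the phenols of A3 compete. The free 7-hydroxyl is para to the CH2OH and opens a para-quinone methide channel. An enol ester is normally polarised to give a 2-acetoxy acetal, so the required flavan regiochemistry depends on the aryl donor overriding the acetoxy group.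
- Comparison: on structure it does more per step (two bonds, two stereocentres against one and one), which is better. On mechanism the relative configuration is more predictable than in a C–H insertion (better), while absolute control by a catalyst acting far from the existing stereocentres is an uncertainty of the same kind (equal). On step economy it is worse before the key step, because ring A and the whole left half must be built de novo. After the key step it needs two deprotections, equal to the chosen plan.

Alternative 2: The cuts are C3a–C7a, C4–C5 and C6–C7. The diyne A5 and the borylalkyne A6 would cyclotrimerise under Cp*RuCl(cod) to the boryl tert-butoxy dihydrobenzofuran A4.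
- In favour: three C–C bonds and two rings in one neutral, atom-economic step. The known meta preference of ruthenacycles puts boron where it is needed. C2 is already present in A5 and is not touched, so the key step has no diastereoselectivity problem. On that point it is better than the chosen plan.
- Against: A5 contains two ynol ethers. One is an ethynyl ether of a hindered secondary alcohol, made under strongly basic conditions; the other is a tert-butoxyalkyne that loses isobutene to a ketene on warming. The stereochemical problem is only moved to the carbinol precursor of A5, whose making needs a selective addition beside the epimerisable aldehyde 12.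
- Comparison: on structure it builds a benzene ring that the chosen plan buys. Mechanistically the cycloaddition is well behaved (equal or better), but the substrate is far more fragile. After the key step it needs C–B oxidation, tert-butyl ether cleavage and hydrogenolysis, three steps against two, and more steps before; it is worse on step economy.

Alternative 3: The cuts are C3a–C3 and C7a–O1. The iodide A8 and the epoxide A9 would be joined under Pd(OAc)2, a triarylphosphine and a bridgehead-substituted norbornene to the nona-O-benzyl ether A7.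
- In favour: A9 would come from 11 by asymmetric dihydroxylation and ring closure, so the route shares everything up to 11. C2 is set by a reagent before the annulation and kept, since its C–O bond is not broken; this is better than relying on a C–H insertion for C2. All protecting groups are benzyl, so one hydrogenolysis finishes the synthesis, one step fewer after the key step. From 11 it is about three steps shorter overall, which is better.
- Against: A8 has two free ortho positions, and each lies between the iodide and a benzyloxy group. The palladacycle would therefore have to form at a crowded site while double alkylation is held back. The epoxide CH2 is next to a bulky diarylmethine. Any Lewis-acid activation of the epoxide invites participation by the ring A ipso carbon. The face selectivity of the dihydroxylation beside the methine must be imposed by the reagent.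
- Comparison: on structure it is the most convergent (better). On mechanism the catalytic cycle has several places to fail (ortho palladation, epoxide opening at divalent palladium, norbornene extrusion, C–O reductive elimination) with the least favourable arene substitution pattern. The chosen key step has one elementary uncertainty, which C–H bond reacts. On step economy it is better.

Key step: step 12

Remark on the chemistry: the absolute sense of induction of the copper–phosphoramidite catalyst (step 6) and of Rh2(PTAD)4 (step 12) cannot be assigned with confidence for these substrates. In each step the ligand or catalyst enantiomer that furnishes the drawn configuration is the one used.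

Step 1
Reactants: 1 (+)-catechin
Product: 2 5,7,3′,4′-tetra-O-benzyl-(+)-catechin
Conditions: BnBr, K2CO3, DMF, 0 °C to rt, under argon
Reagents that add atoms: benzyl bromide, BrCc1ccccc1
Why: Williamson ether synthesis; carbonate ionises the four phenols but not the secondary 3-hydroxyl, and low temperature with exclusion of air limits C2 epimerisation and C-benzylation.

Step 2
Reactants: 2 5,7,3′,4′-tetra-O-benzyl-(+)-catechin
Product: 3 3,5,7,3′,4′-penta-O-benzyl-(+)-catechin
Conditions: NaH, BnBr, Bu4NI (cat.), DMF, 0 °C to rt
Reagents that add atoms: benzyl bromide, BrCc1ccccc1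
Why: Williamson ether synthesis on the secondary alkoxide; with every phenol capped, the quinone methide route to C2 epimerisation is closed, and the acidic hydroxyl is removed before the organometallic steps.

Step 3
Reactants: 3 3,5,7,3′,4′-penta-O-benzyl-(+)-catechin
Product: 4 8-bromo-3,5,7,3′,4′-penta-O-benzyl-(+)-catechin
Conditions: NBS, CH2Cl2, −78 to 0 °C
Reagents that add atoms: N-bromosuccinimide, BrN1C(=O)CCC1=O
Why: Electrophilic aromatic bromination; in 3-O-protected benzylated flavan-3-ols C8 is the more reactive of the two free ring A positions, and one equivalent at low temperature should stop at the monobromide.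

Step 4
Reactants: 5 3,4-bis(benzyloxy)benzaldehyde
Product: 6 rac-1-[3,4-bis(benzyloxy)phenyl]prop-2-en-1-ol
Conditions: CH2=CHMgBr, THF, 0 °C; aq. NH4Cl
Reagents that add atoms: vinylmagnesium bromide, C=C[Mg]Br
Why: Grignard 1,2-addition to an aldehyde; the carbinol centre is racemic and does not matter, because it is lost in the next step.

Step 5
Reactants: 6 rac-1-[3,4-bis(benzyloxy)phenyl]prop-2-en-1-ol
Product: 8 (E)-1,2-bis(benzyloxy)-4-(3-chloroprop-1-en-1-yl)benzene, via allylic chlorosulfite 7 (not isolated)
Conditions: SOCl2, Et2O, 0 °C to rt; used without chromatography on silica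
Reagents that add atoms: thionyl chloride, ClS(Cl)=O
Why: Chlorination with allylic transposition (SNi′): the chlorosulfite collapses to the conjugated, thermodynamically preferred (E)-cinnamyl chloride, a known outcome for 1-arylallyl alcohols.

Step 6
Reactants: 4 8-bromo-3,5,7,3′,4′-penta-O-benzyl-(+)-catechin; 8 (E)-1,2-bis(benzyloxy)-4-(3-chloroprop-1-en-1-yl)benzene
Product: 11 8-[(1R)-1-[3,4-bis(benzyloxy)phenyl]prop-2-en-1-yl]-3,5,7,3′,4′-penta-O-benzyl-(+)-catechin, via C8 aryllithium 9 (not isolated), via C8 arylmagnesium bromide 10 (not isolated)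
Conditions: 4, t-BuLi (2 equiv), Et2O–toluene, −78 °C; MgBr2·OEt2, −78 to 0 °C; slow addition to 8 (1.3 equiv), CuBr·SMe2 (5 mol%), phosphoramidite (BINOL-derived, N,N-bis(1-phenylethyl), axis and both centres of like configuration; 6 mol%, the enantiomer that gives the (R)-methine), CH2Cl2, −78 °C
Reagents that add atoms: none
Why: Copper-catalysed asymmetric allylic arylation (SN2′) of a cinnamyl chloride with an aryl Grignard reagent: oxidative addition anti to chloride at the γ-carbon gives a σ-allyl species of trivalent copper that reductively eliminates to the branched 1,1-diarylpropene. The chiral phosphoramidite on monovalent copper chooses the alkene face and so sets the (R)-methine independently of the remote flavan stereocentres; slow addition in CH2Cl2 suppresses the uncatalysed linear coupling.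

Step 7
Reactants: 11 8-[(1R)-1-[3,4-bis(benzyloxy)phenyl]prop-2-en-1-yl]-3,5,7,3′,4′-penta-O-benzyl-(+)-catechin
Product: 13 (2R)-2-[3,4-bis(benzyloxy)phenyl]-2-(3,5,7,3′,4′-penta-O-benzylcatechin-8-yl)ethanol, via diarylacetaldehyde 12 (not isolated)
Conditions: O3, CH2Cl2–MeOH, −78 °C (Sudan Red 7B end point); NaBH4, −78 to 0 °C
Reagents that add atoms: ozone, [O-][O+]=O
Why: Ozonolysis with reductive work-up; the terminal alkene reacts much faster than the alkoxyarenes and the dye marks the end point. Borohydride added cold reduces the configurationally fragile aldehyde 12 as it is released, so the methine should not epimerise.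

Step 8
Reactants: 14 5-bromoresorcinol
Product: 16 2-bromo-4,6-dihydroxybenzaldehyde, via aryl iminium salt 15 (not isolated)
Conditions: POCl3, DMF, MeCN, 0 °C to rt; H2O, 50 °C
Reagents that add atoms: N,N-dimethylformamide, CN(C)C=O; water, O
Why: Vilsmeier–Haack formylation; resorcinols react para to one hydroxyl and ortho to the other rather than between the two, which here gives the aldehyde flanked by bromine and hydroxyl after hydrolysis of the iminium salt.

Step 9
Reactants: 16 2-bromo-4,6-dihydroxybenzaldehyde
Product: 17 2-bromo-4,6-bis(triisopropylsilyloxy)benzaldehyde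
Conditions: i-Pr3SiOTf, 2,6-lutidine, CH2Cl2, 0 °C to rt
Reagents that add atoms: triisopropylsilyl trifluoromethanesulfonate, CC(C)[Si](C(C)C)(C(C)C)OS(=O)(=O)C(F)(F)F
Why: Silyl ether formation; the triflate is reactive enough for the hydrogen-bonded ortho-hydroxyl. Silyl groups are chosen because silicon, not a C–H bond, then occupies the position 1,5 to the later carbene.

Step 10
Reactants: 13 (2R)-2-[3,4-bis(benzyloxy)phenyl]-2-(3,5,7,3′,4′-penta-O-benzylcatechin-8-yl)ethanol; 17 2-bromo-4,6-bis(triisopropylsilyloxy)benzaldehyde
Product: 18 2-[(2R)-2-[3,4-bis(benzyloxy)phenyl]-2-(3,5,7,3′,4′-penta-O-benzylcatechin-8-yl)ethoxy]-4,6-bis(triisopropylsilyloxy)benzaldehyde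
Conditions: [Pd(allyl)Cl]2 (2.5 mol%), RockPhos (6 mol%), Cs2CO3, toluene, 80 °C; 17 in slight excess
Reagents that add atoms: none
Why: Palladium-catalysed C–O cross-coupling of a primary alcohol with an aryl bromide (Buchwald–Hartwig etherification); the bulky biarylphosphine makes C–O reductive elimination from the divalent palladium alkoxide faster than β-hydride elimination, and the ortho-formyl group speeds oxidative addition. The aryl–O bond is formed so that the CH2 carbon never carries a leaving group; an oxyphosphonium or sulfonate β to ring A would invite a 1,2-aryl shift or elimination.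

Step 11
Reactants: 18 2-[(2R)-2-[3,4-bis(benzyloxy)phenyl]-2-(3,5,7,3′,4′-penta-O-benzylcatechin-8-yl)ethoxy]-4,6-bis(triisopropylsilyloxy)benzaldehyde
Product: 19 (E)-N-tosylhydrazone of 18
Conditions: TsNHNH2, THF–MeOH, 40 °C
Reagents that add atoms: p-toluenesulfonyl hydrazide, Cc1ccc(cc1)S(=O)(=O)NN
Why: Condensation of an aldehyde with a sulfonyl hydrazide to the (E)-hydrazone; the neutral conditions leave the aryl silyl ethers and the methine untouched.

Step 12
Reactants: 19 (E)-N-tosylhydrazone of 18
Product: 22 (2S)-2-[(R)-[3,4-bis(benzyloxy)phenyl](3,5,7,3′,4′-penta-O-benzylcatechin-8-yl)methyl]-4,6-bis(triisopropylsilyloxy)-2,3-dihydrobenzofuran, via hydrazone sodium salt 20 (not isolated), via aryldiazomethane 21 (not isolated)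
Conditions: NaH, THF, 0 °C to rt; solvent exchange; Rh2(PTAD)4 (2 mol%, enantiomer giving the (2S)-dihydrobenzofuran), BnEt3NCl (10 mol%), toluene, 40 °C
Reagents that add atoms: none
Why: Deprotonation gives salt 20, which on gentle warming with the phase-transfer salt loses sulfinate (Bamford–Stevens) and releases diazo compound 21 slowly; Rh2(PTAD)4, a carboxylate dimer of divalent rhodium, converts 21 with loss of N2 into a donor aryl carbene that inserts into one C–H bond of the ether O–CH2 through a three-centre, hydride-shift-like transition state, forming C2–C3. The closest known reaction type is the dirhodium-catalysed intramolecular 1,5 C–H insertion of aryl carbenes from ortho-alkoxybenzaldehyde sulfonylhydrazones to 2-substituted 2,3-dihydrobenzofurans. The one ring closed is the dihydrofuran, by C–C bond formation between the carbene carbon (C3) and the oxygen-bearing methylene (C2), a 1,5 insertion with O1, C7a and C3a already in place. The new stereocentre C2 arises from the choice between the two diastereotopic methylene hydrogens, with retention at carbon; the chiral adamantyl–phthalimide pocket of the catalyst is the controlling element and has to match or override the 1,2-bias of the adjacent (R)-methine. Selectivity for the 1,5 position over the doubly benzylic methine (1,6) rests on the five-membered transition state and on activation of the methylene by the oxygen lone pair. On the carbene ring the ortho substituent is a silyl ether with silicon at the 1,5 position, the benzyl O–CH2 groups are on remote rings, and the carbene has no β-hydrogen for a 1,2-shift. Slow release keeps the concentration of 21 low and so disfavours azine and stilbene formation.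

Step 13
Reactants: 22 (2S)-2-[(R)-[3,4-bis(benzyloxy)phenyl](3,5,7,3′,4′-penta-O-benzylcatechin-8-yl)methyl]-4,6-bis(triisopropylsilyloxy)-2,3-dihydrobenzofuran
Product: 23 (2S)-2-[(R)-[3,4-bis(benzyloxy)phenyl](3,5,7,3′,4′-penta-O-benzylcatechin-8-yl)methyl]-2,3-dihydrobenzofuran-4,6-diol
Conditions: Bu4NF, AcOH, THF, 0 °C
Reagents that add atoms: none
Why: Fluoride-induced cleavage of the aryl silyl ethers; acetic acid buffers the phenoxides against air oxidation, and doing this before hydrogenolysis allows chromatography while the molecule is still lipophilic.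

Step 14
Reactants: 23 (2S)-2-[(R)-[3,4-bis(benzyloxy)phenyl](3,5,7,3′,4′-penta-O-benzylcatechin-8-yl)methyl]-2,3-dihydrobenzofuran-4,6-diol
Product: 24 (2R,3S)-8-[(R)-[(2S)-4,6-dihydroxy-2,3-dihydrobenzofuran-2-yl](3,4-dihydroxyphenyl)methyl]catechin (CNP0280971.2)
Conditions: H2 (1 atm), Pd(OH)2 on carbon, THF–MeOH, rt; filtration, lyophilisation
Reagents that add atoms: none
Why: Hydrogenolysis of the seven benzyl ethers under neutral conditions, as is routine for benzylated flavan-3-ol oligomers; the benzylic C2–O1 bond of ring C and the dihydrofuran should survive, and toluene is the only by-product.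

Compound list
1 | (+)-catechin, (2R,3S) | Oc1cc(O)c2c(c1)O[C@H](c1ccc(O)c(O)c1)[C@@H](O)C2 | starting material
2 | 5,7,3′,4′-tetra-O-benzyl-(+)-catechin | c1c(OCc4ccccc4)cc(OCc4ccccc4)c3c1O[C@H](c5ccc(OCc4ccccc4)c(OCc4ccccc4)c5)[C@@H](O)C3 | intermediate
3 | 3,5,7,3′,4′-penta-O-benzyl-(+)-catechin | c1c(OCc4ccccc4)cc(OCc4ccccc4)c3c1O[C@H](c5ccc(OCc4ccccc4)c(OCc4ccccc4)c5)[C@@H](OCc4ccccc4)C3 | intermediate
4 | 8-bromo-3,5,7,3′,4′-penta-O-benzyl-(+)-catechin | Brc1c(OCc4ccccc4)cc(OCc4ccccc4)c3c1O[C@H](c5ccc(OCc4ccccc4)c(OCc4ccccc4)c5)[C@@H](OCc4ccccc4)C3 | intermediate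
5 | 3,4-bis(benzyloxy)benzaldehyde | O=Cc1ccc(OCc4ccccc4)c(OCc4ccccc4)c1 | starting material
6 | rac-1-[3,4-bis(benzyloxy)phenyl]prop-2-en-1-ol | C=CC(O)c1ccc(OCc4ccccc4)c(OCc4ccccc4)c1 | intermediate
7 | 1-[3,4-bis(benzyloxy)phenyl]prop-2-en-1-yl chlorosulfite | C=CC(OS(Cl)=O)c1ccc(OCc4ccccc4)c(OCc4ccccc4)c1 | intermediate (not isolated)
8 | (E)-1,2-bis(benzyloxy)-4-(3-chloroprop-1-en-1-yl)benzene | ClC/C=C/c1ccc(OCc4ccccc4)c(OCc4ccccc4)c1 | intermediate
9 | (3,5,7,3′,4′-penta-O-benzylcatechin-8-yl)lithium | [Li]c1c(OCc4ccccc4)cc(OCc4ccccc4)c3c1O[C@H](c5ccc(OCc4ccccc4)c(OCc4ccccc4)c5)[C@@H](OCc4ccccc4)C3 | intermediate (not isolated)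
10 | (3,5,7,3′,4′-penta-O-benzylcatechin-8-yl)magnesium bromide | Br[Mg]c1c(OCc4ccccc4)cc(OCc4ccccc4)c3c1O[C@H](c5ccc(OCc4ccccc4)c(OCc4ccccc4)c5)[C@@H](OCc4ccccc4)C3 | intermediate (not isolated)
11 | 8-[(1R)-1-[3,4-bis(benzyloxy)phenyl]prop-2-en-1-yl]-3,5,7,3′,4′-penta-O-benzyl-(+)-catechin | C=C[C@H](c5ccc(OCc4ccccc4)c(OCc4ccccc4)c5)c5c(OCc4ccccc4)cc(OCc4ccccc4)c3c5O[C@H](c5ccc(OCc4ccccc4)c(OCc4ccccc4)c5)[C@@H](OCc4ccccc4)C3 | intermediate
12 | (2R)-2-[3,4-bis(benzyloxy)phenyl]-2-(3,5,7,3′,4′-penta-O-benzylcatechin-8-yl)acetaldehyde | O=C[C@H](c5ccc(OCc4ccccc4)c(OCc4ccccc4)c5)c5c(OCc4ccccc4)cc(OCc4ccccc4)c3c5O[C@H](c5ccc(OCc4ccccc4)c(OCc4ccccc4)c5)[C@@H](OCc4ccccc4)C3 | intermediate (not isolated)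
13 | (2R)-2-[3,4-bis(benzyloxy)phenyl]-2-(3,5,7,3′,4′-penta-O-benzylcatechin-8-yl)ethanol | OC[C@H](c5ccc(OCc4ccccc4)c(OCc4ccccc4)c5)c5c(OCc4ccccc4)cc(OCc4ccccc4)c3c5O[C@H](c5ccc(OCc4ccccc4)c(OCc4ccccc4)c5)[C@@H](OCc4ccccc4)C3 | intermediate
14 | 5-bromoresorcinol (5-bromobenzene-1,3-diol) | Oc1cc(O)cc(Br)c1 | starting material
15 | N-[(2-bromo-4,6-dihydroxyphenyl)methylidene]-N-methylmethanaminium chloride | C[N+](C)=Cc1c(Br)cc(O)cc1O.[Cl-] | intermediate (not isolated)
16 | 2-bromo-4,6-dihydroxybenzaldehyde | O=Cc1c(Br)cc(O)cc1O | intermediate
17 | 2-bromo-4,6-bis(triisopropylsilyloxy)benzaldehyde | O=Cc1c(Br)cc(O[Si](C(C)C)(C(C)C)C(C)C)cc1O[Si](C(C)C)(C(C)C)C(C)C | intermediate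
18 | 2-[(2R)-2-[3,4-bis(benzyloxy)phenyl]-2-(3,5,7,3′,4′-penta-O-benzylcatechin-8-yl)ethoxy]-4,6-bis(triisopropylsilyloxy)benzaldehyde | O=Cc1c(OC[C@H](c5ccc(OCc4ccccc4)c(OCc4ccccc4)c5)c5c(OCc4ccccc4)cc(OCc4ccccc4)c3c5O[C@H](c5ccc(OCc4ccccc4)c(OCc4ccccc4)c5)[C@@H](OCc4ccccc4)C3)cc(O[Si](C(C)C)(C(C)C)C(C)C)cc1O[Si](C(C)C)(C(C)C)C(C)C | intermediate
19 | (E)-N-tosylhydrazone of 18 | Cc1ccc(cc1)S(=O)(=O)N/N=C/c1c(OC[C@H](c5ccc(OCc4ccccc4)c(OCc4ccccc4)c5)c5c(OCc4ccccc4)cc(OCc4ccccc4)c3c5O[C@H](c5ccc(OCc4ccccc4)c(OCc4ccccc4)c5)[C@@H](OCc4ccccc4)C3)cc(O[Si](C(C)C)(C(C)C)C(C)C)cc1O[Si](C(C)C)(C(C)C)C(C)C | intermediate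
20 | sodium salt of 19 | [Na+].Cc1ccc(cc1)S(=O)(=O)[N-]/N=C/c1c(OC[C@H](c5ccc(OCc4ccccc4)c(OCc4ccccc4)c5)c5c(OCc4ccccc4)cc(OCc4ccccc4)c3c5O[C@H](c5ccc(OCc4ccccc4)c(OCc4ccccc4)c5)[C@@H](OCc4ccccc4)C3)cc(O[Si](C(C)C)(C(C)C)C(C)C)cc1O[Si](C(C)C)(C(C)C)C(C)C | intermediate (not isolated)
21 | aryldiazomethane from 20 | [N-]=[N+]=Cc1c(OC[C@H](c5ccc(OCc4ccccc4)c(OCc4ccccc4)c5)c5c(OCc4ccccc4)cc(OCc4ccccc4)c3c5O[C@H](c5ccc(OCc4ccccc4)c(OCc4ccccc4)c5)[C@@H](OCc4ccccc4)C3)cc(O[Si](C(C)C)(C(C)C)C(C)C)cc1O[Si](C(C)C)(C(C)C)C(C)C | intermediate (not isolated)
22 | (2S)-2-[(R)-[3,4-bis(benzyloxy)phenyl](3,5,7,3′,4′-penta-O-benzylcatechin-8-yl)methyl]-4,6-bis(triisopropylsilyloxy)-2,3-dihydrobenzofuran | CC(C)[Si](C(C)C)(C(C)C)Oc1cc(O[Si](C(C)C)(C(C)C)C(C)C)c2c(c1)O[C@H]([C@H](c1ccc(OCc4ccccc4)c(OCc4ccccc4)c1)c1c(OCc4ccccc4)cc(OCc4ccccc4)c3c1O[C@H](c1ccc(OCc4ccccc4)c(OCc4ccccc4)c1)[C@@H](OCc4ccccc4)C3)C2 | intermediate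
23 | (2S)-2-[(R)-[3,4-bis(benzyloxy)phenyl](3,5,7,3′,4′-penta-O-benzylcatechin-8-yl)methyl]-2,3-dihydrobenzofuran-4,6-diol | Oc1cc(O)c2c(c1)O[C@H]([C@H](c5ccc(OCc4ccccc4)c(OCc4ccccc4)c5)c5c(OCc4ccccc4)cc(OCc4ccccc4)c3c5O[C@H](c5ccc(OCc4ccccc4)c(OCc4ccccc4)c5)[C@@H](OCc4ccccc4)C3)C2 | intermediate
24 | (2R,3S)-8-[(R)-[(2S)-4,6-dihydroxy-2,3-dihydrobenzofuran-2-yl](3,4-dihydroxyphenyl)methyl]catechin (CNP0280971.2) | Oc1cc(O)c2c(c1)O[C@H]([C@H](c1ccc(O)c(O)c1)c1c(O)cc(O)c3c1O[C@H](c1ccc(O)c(O)c1)[C@@H](O)C3)C2 | target

Total: 14 steps. Longest linear sequence: 10 steps from 1 (steps 1, 2, 3, 6, 7, 10, 11, 12, 13, 14). Steps 4 and 5 give 8, and steps 8 and 9 give 17, as side branches.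

Least certain steps

Step 12 (key step). The most likely failure is poor discrimination between the two diastereotopic O–CH2 hydrogens, because the catalyst must work beside a bulky diarylmethine whose own bias is unknown. Next in likelihood are competing 1,6 insertion into the doubly benzylic C–H bond, which is an excellent hydride donor, and dimerisation of the electron-rich diazo compound if it accumulates. The fallback sets out from 19 and comes back at 22. It keeps the disconnection but changes the mechanism of ring closure from two-electron carbenoid insertion to metalloradical catalysis with the chiral amidoporphyrin complex of divalent cobalt [Co(3,5-DitBu-ChenPhyrin)] on the same salt 20. There the cobalt-bound carbene radical abstracts a hydrogen atom from the O–CH2 group through a six-membered array, and the resulting α-oxy radical closes the ring by radical substitution. This pathway has a strong intrinsic preference for the 1,5 position, a different chiral environment and little tendency to carbene dimerisation. The C2 epimers are diastereomers and can be separated by chromatography in either mode. No new compound is made.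

Step 6. The likely failures are low face selectivity, or leakage to the linear coupling product, because a Grignard reagent with two ortho oxygen substituents has not been tried in this catalytic reaction and its reductive elimination may be slow. The fallback sets out from 5 (with 10 generated from 4 as before) and comes back at 13. It replaces catalyst control by chirality transfer:
- Claisen–Schmidt condensation of 5 with acetone (aq. NaOH) would give (E)-4-[3,4-bis(benzyloxy)phenyl]but-3-en-2-one F1.
- Reduction with (R)-2-methyl-CBS-oxazaborolidine and catecholborane would give (S,E)-4-[3,4-bis(benzyloxy)phenyl]but-3-en-2-ol F2.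
- Esterification with picolinic acid (DCC, DMAP) would give the (S)-picolinate F3.
- Anti-selective SN2′ displacement of F3 by 10 with CuBr·SMe2 would give the (E)-1,1-diarylbut-2-ene F4 with the (R)-methine: the nucleophile enters opposite to the chelated leaving group from the conformer with the carbinol hydrogen eclipsing the alkene.
- Ozonolysis of F4 with NaBH4 work-up as in step 7 would give 13.

Step 10. The likely failures are β-hydride elimination from the palladium alkoxide, transfer of a silyl group from the activated aryl silyl ether to the alkoxide, and hemiacetal-derived side reactions of the formyl group; all grow with temperature and base strength. The fallback sets out from 13 and comes back at 18, and it forms the alkyl–O bond in place of the aryl–O bond. Commercial 2,4,6-trihydroxybenzaldehyde would be silylated twice (i-Pr3SiCl, imidazole, DMF), the hydrogen-bonded ortho-hydroxyl staying free, to give 2-hydroxy-4,6-bis(triisopropylsilyloxy)benzaldehyde F5. Mitsunobu etherification of 13 with an excess of F5 (PPh3, DIAD, toluene, 0 °C, high concentration) would give 18. Its own risk is participation of the ring A ipso carbon in the oxyphosphonium intermediate, which is why it is not the first choice.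

Step 7. The likely failures are over-oxidation of the trialkoxyarene rings by ozone if the end point is missed, and epimerisation of the methine through enolisation of 12 if the reduction lags. The fallback sets out from 11 and comes back at 13. Dihydroxylation (K2OsO4·2H2O cat., N-methylmorpholine N-oxide, acetone–water) leaves the arenes untouched and would give the 3,3-diarylpropane-1,2-diol F6 as a mixture of carbinol epimers. Cleavage with NaIO4 in buffered THF–water at 0 °C, followed directly by NaBH4 in the same flask, would give 13 through 12.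

## Further compounds

F0 | step 12 | none | none
F1 | step 6 | (E)-4-[3,4-bis(benzyloxy)phenyl]but-3-en-2-one | CC(=O)/C=C/c1ccc(OCc4ccccc4)c(OCc4ccccc4)c1
F2 | step 6 | (S,E)-4-[3,4-bis(benzyloxy)phenyl]but-3-en-2-ol | C[C@H](O)/C=C/c1ccc(OCc4ccccc4)c(OCc4ccccc4)c1
F3 | step 6 | (S,E)-4-[3,4-bis(benzyloxy)phenyl]but-3-en-2-yl pyridine-2-carboxylate | C[C@H](OC(=O)c1ccccn1)/C=C/c1ccc(OCc4ccccc4)c(OCc4ccccc4)c1
F4 | step 6 | 8-[(1R,2E)-1-[3,4-bis(benzyloxy)phenyl]but-2-en-1-yl]-3,5,7,3′,4′-penta-O-benzyl-(+)-catechin | C/C=C/[C@H](c5ccc(OCc4ccccc4)c(OCc4ccccc4)c5)c5c(OCc4ccccc4)cc(OCc4ccccc4)c3c5O[C@H](c5ccc(OCc4ccccc4)c(OCc4ccccc4)c5)[C@@H](OCc4ccccc4)C3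
F5 | step 10 | 2-hydroxy-4,6-bis(triisopropylsilyloxy)benzaldehyde | O=Cc1c(O)cc(O[Si](C(C)C)(C(C)C)C(C)C)cc1O[Si](C(C)C)(C(C)C)C(C)C
F6 | step 7 | (3R)-3-[3,4-bis(benzyloxy)phenyl]-3-(3,5,7,3′,4′-penta-O-benzylcatechin-8-yl)propane-1,2-diol, both C2 epimers | OCC(O)[C@H](c5ccc(OCc4ccccc4)c(OCc4ccccc4)c5)c5c(OCc4ccccc4)cc(OCc4ccccc4)c3c5O[C@H](c5ccc(OCc4ccccc4)c(OCc4ccccc4)c5)[C@@H](OCc4ccccc4)C3
A1 | alternative 1 | hepta-O-benzyl ether 3-O-acetate of the target with free flavan 7-hydroxyl | c4ccccc4COc1cc(OCc4ccccc4)c2c(c1)O[C@H]([C@H](c1ccc(OCc4ccccc4)c(OCc4ccccc4)c1)c1c(O)cc(OCc4ccccc4)c3c1O[C@H](c1ccc(OCc4ccccc4)c(OCc4ccccc4)c1)[C@@H](OC(C)=O)C3)C2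
A2 | alternative 1 | (E)-2-[3,4-bis(benzyloxy)phenyl]vinyl acetate | CC(=O)O/C=C/c1ccc(OCc4ccccc4)c(OCc4ccccc4)c1
A3 | alternative 1 | 6-benzyloxy-2,4-dihydroxybenzyl alcohol carrying at C3 the (R)-[3,4-bis(benzyloxy)phenyl][(2S)-4,6-bis(benzyloxy)-2,3-dihydrobenzofuran-2-yl]methyl group | OCc1c(OCc4ccccc4)cc(O)c(c1O)[C@@H](c1ccc(OCc4ccccc4)c(OCc4ccccc4)c1)[C@@H]1Cc2c(OCc4ccccc4)cc(OCc4ccccc4)cc2O1
A4 | alternative 2 | 4-tert-butoxy-6-(pinacolboryl)-2,3-dihydrobenzofuran with the hepta-O-benzyl lower half | CC1(C)OB(OC1(C)C)c1cc(OC(C)(C)C)c2c(c1)O[C@H]([C@H](c1ccc(OCc4ccccc4)c(OCc4ccccc4)c1)c1c(OCc4ccccc4)cc(OCc4ccccc4)c3c1O[C@H](c1ccc(OCc4ccccc4)c(OCc4ccccc4)c1)[C@@H](OCc4ccccc4)C3)C2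
A5 | alternative 2 | ethynyl ether of the homopropargylic alcohol with a tert-butoxyalkyne terminus | C#CO[C@@H](CC#COC(C)(C)C)[C@H](c5ccc(OCc4ccccc4)c(OCc4ccccc4)c5)c5c(OCc4ccccc4)cc(OCc4ccccc4)c3c5O[C@H](c5ccc(OCc4ccccc4)c(OCc4ccccc4)c5)[C@@H](OCc4ccccc4)C3
A6 | alternative 2 | 2-ethynyl-4,4,5,5-tetramethyl-1,3,2-dioxaborolane | C#CB1OC(C)(C)C(C)(C)O1
A7 | alternative 3 | nona-O-benzyl ether of the target | c4ccccc4COc1cc(OCc4ccccc4)c2c(c1)O[C@H]([C@H](c1ccc(OCc4ccccc4)c(OCc4ccccc4)c1)c1c(OCc4ccccc4)cc(OCc4ccccc4)c3c1O[C@H](c1ccc(OCc4ccccc4)c(OCc4ccccc4)c1)[C@@H](OCc4ccccc4)C3)C2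
A8 | alternative 3 | 1,3-bis(benzyloxy)-5-iodobenzene | Ic1cc(OCc2ccccc2)cc(OCc2ccccc2)c1
A9 | alternative 3 | (2R)-2-[(R)-[3,4-bis(benzyloxy)phenyl](3,5,7,3′,4′-penta-O-benzylcatechin-8-yl)methyl]oxirane | C1O[C@@H]1[C@H](c5ccc(OCc4ccccc4)c(OCc4ccccc4)c5)c5c(OCc4ccccc4)cc(OCc4ccccc4)c3c5O[C@H](c5ccc(OCc4ccccc4)c(OCc4ccccc4)c5)[C@@H](OCc4ccccc4)C3
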